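**Plan**

- Retrosynthesis: the enol ester C–O bond, the C5–C6 bond of the acetonyl arm, the C15–O ether bond and the C3–C18 bond are cut first. The carbocyclic core then goes back to a bicyclo[4.3.1]decanone ester, in which the C10–C11 bond and the C2–C1–C11 connection of ring A are undone together.
- Enabling feature: C1, the one-carbon bridge shared by rings A and B, lies between the quaternary, methyl-bearing C11 and C2, and C2 carries C3, which can be a ketone. C1–C2–C11 can therefore be folded back into a cyclopropane on a cyclopentane (C2, C14, C13, C12, C11), that is a 1-acyl-5-methylbicyclo[3.1.0]hexane.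
- Forward: the six-membered ring of (S)-limonene is cut and reclosed to a cyclopentenal, the acyl chain and the cyclopropane are added, and a ketyl radical cascade enlarges the cyclopentane to ring A by one carbon while it closes ring B. Ring C follows by hydroalkoxylation, then C3/C4 oxidation, the C5 arm and the enol ester.
- Stereochemistry: C14 comes from limonene and directs C2, C10 and C11 in the cascade. C3 is set by dihydroxylation from the convex face, C5 by hydrogen-atom transfer, and the E enol ester by syn-hydroboration and a stereoretentive copper coupling.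

Key step: step 7

Atom numbers used below: C1 bridging CH2; C2 and C11 bridgeheads (C11 bears the methyl); C3 carbinol carbon; C4 ring ketone; C5 acetonyl-bearing carbon; C6/C7 acetonyl CH2 and C=O; C8=C9 enol ester alkene (C9 on C10); C12–C14 the other carbons of ring A; C15 the CMe2 carbon; C18 the OCH2 carbon. Ring A is the six-membered carbocycle (C1, C2, C14, C13, C12, C11), ring B the seven-membered carbocycle (C1–C5, C10, C11), ring C the oxane.

Remark: the cyclopropane formed in step 4 may be a mixture of the two ring-fusion diastereomers; both give the same radical in step 7, and the SMILES show the expected major one.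

**Route**

Step 1
Reactants: 1 (S)-(−)-limonene
Product: 3 (3S)-6-oxo-3-(prop-1-en-2-yl)heptanal, via secondary ozonide 2 (not isolated)
Conditions: O3 (1 equiv), CH2Cl2, −78 °C; then PPh3, −78 °C to rt
Reagents that add atoms: ozone ([O-][O+]=O)
Why: Chemoselective ozonolysis with reductive work-up: the electron-richer trisubstituted ring alkene should react with ozone before the 1,1-disubstituted isopropenyl group, and the stereocentre (C14 of the target) is not touched.

Step 2
Reactants: 3 (3S)-6-oxo-3-(prop-1-en-2-yl)heptanal
Product: 5 (5R)-2-methyl-5-(prop-1-en-2-yl)cyclopent-1-ene-1-carbaldehyde, via aldol adduct 4 (not isolated)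
Conditions: piperidine (cat.), AcOH (cat.), toluene, 80 °C
Reagents that add atoms: none
Why: Intramolecular aldol condensation under amine–acid catalysis: the aldehyde enamine adds to the methyl ketone (five-membered ring) and loss of water gives the conjugated cyclopentenal, so no new stereocentre remains.

Step 3
Reactants: 5 (5R)-2-methyl-5-(prop-1-en-2-yl)cyclopent-1-ene-1-carbaldehyde; 6 but-3-en-1-ylmagnesium bromide
Product: 7 1-[(5R)-2-methyl-5-(prop-1-en-2-yl)cyclopent-1-en-1-yl]pent-4-en-1-ol (both carbinol epimers)
Conditions: THF, −78 to 0 °C; then aq. NH4Cl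
Reagents that add atoms: none
Why: Grignard 1,2-addition to the hindered enal gives the allylic alcohol; the carbinol centre forms without control, which is harmless because it is oxidised in step 5.

Step 4
Reactants: 7 1-[(5R)-2-methyl-5-(prop-1-en-2-yl)cyclopent-1-en-1-yl]pent-4-en-1-ol
Product: 8 1-[5-methyl-2-(prop-1-en-2-yl)bicyclo[3.1.0]hexan-1-yl]pent-4-en-1-ol (cyclopropane CH2 anti to the isopropenyl group)
Conditions: Et2Zn, CH2I2, CH2Cl2, −10 to 0 °C
Reagents that add atoms: diiodomethane (ICI)
Why: Hydroxyl-directed Simmons–Smith cyclopropanation: the zinc alkoxide delivers CH2 (the future C1) to the allylic tetrasubstituted alkene much faster than to the two remote alkenes and mainly anti to the isopropenyl group, and either ring-fusion diastereomer serves because both cyclopropane stereocentres are erased in step 7.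

Step 5
Reactants: 8 1-[5-methyl-2-(prop-1-en-2-yl)bicyclo[3.1.0]hexan-1-yl]pent-4-en-1-ol
Product: 9 1-[5-methyl-2-(prop-1-en-2-yl)bicyclo[3.1.0]hexan-1-yl]pent-4-en-1-one
Conditions: Dess–Martin periodinane, NaHCO3, CH2Cl2, rt
Reagents that add atoms: none
Why: Dess–Martin oxidation of the secondary cyclopropyl carbinol to the ketone under buffered conditions that spare the cyclopropane and the alkenes; the carbinol epimers converge.

Step 6
Reactants: 9 1-[5-methyl-2-(prop-1-en-2-yl)bicyclo[3.1.0]hexan-1-yl]pent-4-en-1-one; 10 methyl acrylate
Product: 11 methyl (2E)-6-[5-methyl-2-(prop-1-en-2-yl)bicyclo[3.1.0]hexan-1-yl]-6-oxohex-2-enoate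
Conditions: second-generation Grubbs catalyst RuCl2(=CHPh)(PCy3)(H2IMes) (5 mol%), CH2Cl2, 40 °C
Reagents that add atoms: none
Why: Olefin cross-metathesis of the monosubstituted alkene with the electron-poor acrylate should give the E enoate, the hindered 1,1-disubstituted isopropenyl group staying out of the metathesis.

Step 7
Reactants: 11 methyl (2E)-6-[5-methyl-2-(prop-1-en-2-yl)bicyclo[3.1.0]hexan-1-yl]-6-oxohex-2-enoate
Product: 13 methyl 2-[1-methyl-5-oxo-7-(prop-1-en-2-yl)bicyclo[4.3.1]decan-2-yl]acetate (isopropenyl on the face of ring A opposite to the four-carbon bridge; acetate arm on the methyl side of C10), via ring-enlarged C11 radical enolate 12 (not isolated)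
Conditions: SmI2 (2.5 equiv, slow addition), HMPA, t-BuOH, THF, −78 to −20 °C; then aq. NH4Cl
Reagents that add atoms: none
Why: Proposed new method: single-electron reduction of the ketone gives a ketyl whose cyclopropane breaks at the C2–C11 bond (the acyl group on the bridgehead can align with either vicinal bond, and only this cleavage gives a tertiary radical), so the cyclopentane C2–C14–C13–C12–C11 takes up C1 and becomes ring A; the C11 radical then adds to C10, the β-carbon of the enoate, and the α-ester radical is reduced and protonated. The closest known reactions are SmI2-induced cyclopropyl ketone opening followed by 5-exo radical cyclisation and the Dowd–Beckwith one-carbon ring expansion; new here are the cleavage of the endocyclic bond and a ring closure that bridges the enlarged ring. Ring A arises by β-scission of the cyclopropylcarbinyl-type ketyl (ring enlargement from five to six), ring B by 7-exo-trig radical addition. C11 and C2 are tied to each other by the tether (the four-carbon bridge can span C2 and C11 only cis, and the bridgehead enolate can be protonated only from outside), their sense relative to C14 should follow from allylic 1,3-strain in the samarium enolate, which holds the isopropenyl group axial so that the chain closes on the opposite face, and at C10 the ester arm should take the position next to the C11 methyl and away from C12 of ring A. The step needs cleavage of the internal over the external cyclopropane bond and ring closure of the tertiary radical before its reduction or hydrogen transfer; the first is secured by radical stability and reversible ring opening, the second by slow addition of SmI2 and the polarity match between a nucleophilic tertiary radical and the enoate.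

Step 8
Reactants: 13 methyl 2-[1-methyl-5-oxo-7-(prop-1-en-2-yl)bicyclo[4.3.1]decan-2-yl]acetate
Product: 14 methyl 2-[1-methyl-7-(prop-1-en-2-yl)-5-(trifluoromethylsulfonyloxy)bicyclo[4.3.1]dec-4-en-2-yl]acetate
Conditions: KN(SiMe3)2, THF, −78 °C, PhNTf2 present from the start
Reagents that add atoms: N-phenylbis(trifluoromethanesulfonimide) (O=S(=O)(N(c1ccccc1)S(=O)(=O)C(F)(F)F)C(F)(F)F)
Why: Kinetic enolate formation can occur only toward C4 (C2 is a bridgehead) and is faster at the ketone than at the ester, and O-sulfonylation with PhNTf2 gives the enol triflate.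

Step 9
Reactants: 14 methyl 2-[1-methyl-7-(prop-1-en-2-yl)-5-(trifluoromethylsulfonyloxy)bicyclo[4.3.1]dec-4-en-2-yl]acetate
Product: 15 methyl 2-[5-(hydroxymethyl)-1-methyl-7-(prop-1-en-2-yl)bicyclo[4.3.1]dec-4-en-2-yl]acetate
Conditions: Bu3SnCH2OH, Pd(PPh3)4 (zerovalent palladium, 5 mol%), LiCl, 1,4-dioxane, 100 °C
Reagents that add atoms: (tributylstannyl)methanol (OC[Sn](CCCC)(CCCC)CCCC)
Why: Stille cross-coupling of the enol triflate with the hydroxymethylstannane brings in C18 as a free primary alcohol without moving the C3=C4 double bond.

Step 10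
Reactants: 15 methyl 2-[5-(hydroxymethyl)-1-methyl-7-(prop-1-en-2-yl)bicyclo[4.3.1]dec-4-en-2-yl]acetate
Product: 16 tricyclic ether ester (ring C closed between C18–O and C15; C3=C4 alkene; CH2CO2Me on C10)
Conditions: Co(salen) (N,N′-bis(salicylidene)ethylenediamine cobalt complex, divalent cobalt, 5 mol%), N-fluoro-2,4,6-trimethylpyridinium triflate, PhSiH3, PhCF3, 0 °C to rt
Reagents that add atoms: none
Why: Radical–polar crossover hydroalkoxylation by metal-hydride hydrogen atom transfer: the cobalt hydride adds H to the terminal carbon of the 1,1-disubstituted alkene, the tertiary C15 radical is oxidised and captured by the C18 hydroxyl in a Markovnikov 6-exo closure of ring C, and no stereocentre is created because C15 carries two methyl groups.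

Step 11
Reactants: 16 tricyclic ether ester
Product: 17 tricyclic aldehyde (CH2CHO on C10)
Conditions: i-Bu2AlH (1.1 equiv), CH2Cl2, −78 °C; then aq. potassium sodium tartrate
Reagents that add atoms: none
Why: Partial reduction of the methyl ester with i-Bu2AlH at low temperature stops at the aluminium hemiacetal, which releases the aldehyde on work-up; nothing else in 16 is reducible.

Step 12
Reactants: 17 tricyclic aldehyde
Product: 19 tricyclic alkyne (ethynyl on C10), via alkenyl nonaflate 18 (not isolated)
Conditions: C4F9SO2F, P2-Et phosphazene base, DMF, −20 °C to rt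
Reagents that add atoms: none
Why: One-pot nonaflation–elimination: the aldehyde enolate is O-sulfonylated and the phosphazene base then removes the sulfonic acid from the alkenyl nonaflate (E2) to give the terminal alkyne, the C10 stereocentre not being involved.

Step 13
Reactants: 19 tricyclic alkyne
Product: 20 3,4-cis-diol (both hydroxyls on the face of ring B away from rings A and C)
Conditions: OsO4 (2 mol%), NMO, acetone/H2O, rt
Reagents that add atoms: N-methylmorpholine N-oxide (C[N+]1([O-])CCOCC1); water (O)
Why: Catalytic syn-dihydroxylation: OsO4 should add to the strained trisubstituted C3=C4 alkene from the convex face away from rings A and C, which places the C3 hydroxyl cis to H2 as in the target, and the terminal alkyne is inert.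

Step 14
Reactants: 20 3,4-cis-diol
Product: 21 (E)-alkenyl pinacol boronate diol
Conditions: pinacolborane (excess), Cp2Zr(H)Cl (10 mol%), Et3N (10 mol%), CH2Cl2, rt; aqueous work-up
Reagents that add atoms: pinacolborane ([H]B1OC(C)(C)C(C)(C)O1)
Why: Zirconocene-catalysed hydroboration with pinacolborane adds H–B syn across the terminal alkyne with boron on the terminal carbon, which fixes the E alkenyl boronate.

Step 15
Reactants: 21 (E)-alkenyl pinacol boronate diol
Product: 22 3-hydroxy-4-ketone boronate
Conditions: IBX, DMSO, rt
Reagents that add atoms: none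
Why: IBX oxidises the secondary C4 hydroxyl of the secondary–tertiary diol to the ketone without glycol cleavage, and the tertiary C3 hydroxyl and the boronate ester stay intact.

Step 16
Reactants: 22 3-hydroxy-4-ketone boronate
Product: 24 5-methylene ketone boronate (exocyclic enone), via Mannich base 23 (not isolated)
Conditions: (CH2O)n, i-Pr2NH·CF3CO2H, THF, 65 °C
Reagents that add atoms: formaldehyde (C=O)
Why: Mannich-type α-methylenation: C5 is the only enolisable position of the C4 ketone (C3 is quaternary), the iminium ion from formaldehyde and the amine salt adds there, and β-elimination of the amine gives the exocyclic enone.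

Step 17
Reactants: 24 5-methylene ketone boronate; 25 acetaldehyde
Product: 26 5-acetonyl diketone boronate (acetonyl arm trans to the C10 side chain)
Conditions: MeCHO (excess), (n-Bu4N)4[W10O32] (2 mol%), MeCN, 390 nm, rt
Reagents that add atoms: none
Why: Decatungstate-photocatalysed hydroacylation (Giese-type addition): the acetyl radical formed by hydrogen abstraction from acetaldehyde adds to the unhindered methylene carbon, and back hydrogen transfer to the C5 radical from the convex face should set C5 with the acetonyl arm trans to the C10 side chain.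

Step 18
Reactants: 26 5-acetonyl diketone boronate; 27 3-methylbut-2-enoic acid
Product: 28 target CNP0237201.1
Conditions: Cu(OAc)2 (2 equiv), Et3N, 4 Å molecular sieves, CH2Cl2, dry air, rt
Reagents that add atoms: none
Why: Chan–Lam-type copper-mediated C–O coupling of the alkenyl boronate with the carboxylic acid forms the enol ester with retention of the E geometry under mild conditions that tolerate the ketones and the tertiary alcohol.

**Compound list**

1 | (S)-(−)-limonene, (4S)-1-methyl-4-(prop-1-en-2-yl)cyclohex-1-ene | CC1=CC[C@H](CC1)C(C)=C | starting material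
2 | secondary ozonide of the ring alkene of 1 (mixture at the two acetal carbons) | CC12CC[C@@H](CC(O1)OO2)C(C)=C | intermediate
3 | (3S)-6-oxo-3-(prop-1-en-2-yl)heptanal | O=CC[C@H](CCC(C)=O)C(C)=C | intermediate
4 | aldol adduct, 2-hydroxy-2-methyl-5-(prop-1-en-2-yl)cyclopentane-1-carbaldehyde | O=CC1C(C)(O)CC[C@@H]1C(C)=C | intermediate
5 | (5R)-2-methyl-5-(prop-1-en-2-yl)cyclopent-1-ene-1-carbaldehyde | O=CC1=C(C)CC[C@@H]1C(C)=C | intermediate
6 | but-3-en-1-ylmagnesium bromide | C=CCC[Mg]Br | starting material
7 | 1-[(5R)-2-methyl-5-(prop-1-en-2-yl)cyclopent-1-en-1-yl]pent-4-en-1-ol (carbinol epimers) | C=CCCC(O)C1=C(C)CC[C@@H]1C(C)=C | intermediate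
8 | 1-[5-methyl-2-(prop-1-en-2-yl)bicyclo[3.1.0]hexan-1-yl]pent-4-en-1-ol (CH2 anti to isopropenyl; carbinol epimers) | C=CCCC(O)[C@]12C[C@@]1(C)CC[C@@H]2C(C)=C | intermediate
9 | 1-[5-methyl-2-(prop-1-en-2-yl)bicyclo[3.1.0]hexan-1-yl]pent-4-en-1-one | C=CCCC(=O)[C@]12C[C@@]1(C)CC[C@@H]2C(C)=C | intermediate
10 | methyl acrylate | C=CC(=O)OC | starting material
11 | methyl (2E)-6-[5-methyl-2-(prop-1-en-2-yl)bicyclo[3.1.0]hexan-1-yl]-6-oxohex-2-enoate | COC(=O)/C=C/CCC(=O)[C@]12C[C@@]1(C)CC[C@@H]2C(C)=C | intermediate
12 | ring-enlarged C11 radical enolate (samarium enolate drawn as the enol) | COC(=O)/C=C/CCC(O)=C1C[C](C)CC[C@@H]1C(C)=C | intermediate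
13 | methyl 2-[1-methyl-5-oxo-7-(prop-1-en-2-yl)bicyclo[4.3.1]decan-2-yl]acetate | COC(=O)C[C@H]1CCC(=O)[C@H]2C[C@]1(C)CC[C@@H]2C(C)=C | intermediate
14 | enol triflate of 13 (C3=C4) | COC(=O)C[C@H]1CC=C(OS(=O)(=O)C(F)(F)F)[C@H]2C[C@]1(C)CC[C@@H]2C(C)=C | intermediate
15 | methyl 2-[5-(hydroxymethyl)-1-methyl-7-(prop-1-en-2-yl)bicyclo[4.3.1]dec-4-en-2-yl]acetate | COC(=O)C[C@H]1CC=C(CO)[C@H]2C[C@]1(C)CC[C@@H]2C(C)=C | intermediate
16 | tricyclic ether ester (rings A, B, C; C3=C4 alkene) | COC(=O)C[C@H]1CC=C2COC(C)(C)[C@H]3CC[C@@]1(C)C[C@H]23 | intermediate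
17 | tricyclic aldehyde | O=CC[C@H]1CC=C2COC(C)(C)[C@H]3CC[C@@]1(C)C[C@H]23 | intermediate
18 | alkenyl nonaflate of 17 (E/Z mixture) | FC(F)(F)C(F)(F)C(F)(F)C(F)(F)S(=O)(=O)OC=C[C@H]1CC=C2COC(C)(C)[C@H]3CC[C@@]1(C)C[C@H]23 | intermediate
19 | tricyclic alkyne | C#C[C@H]1CC=C2COC(C)(C)[C@H]3CC[C@@]1(C)C[C@H]23 | intermediate
20 | 3,4-cis-diol | C#C[C@H]1C[C@@H](O)[C@]2(O)COC(C)(C)[C@H]3CC[C@@]1(C)C[C@H]23 | intermediate
21 | (E)-alkenyl pinacol boronate diol | CC1(C)OB(/C=C/[C@H]2C[C@@H](O)[C@]3(O)COC(C)(C)[C@H]4CC[C@@]2(C)C[C@H]34)OC1(C)C | intermediate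
22 | 3-hydroxy-4-ketone boronate | CC1(C)OB(/C=C/[C@H]2CC(=O)[C@]3(O)COC(C)(C)[C@H]4CC[C@@]2(C)C[C@H]34)OC1(C)C | intermediate
23 | Mannich base (5-diisopropylaminomethyl ketone, mixture at C5) | CC1(C)OB(/C=C/[C@H]2C(CN(C(C)C)C(C)C)C(=O)[C@]3(O)COC(C)(C)[C@H]4CC[C@@]2(C)C[C@H]34)OC1(C)C | intermediate
24 | 5-methylene ketone boronate | CC1(C)OB(/C=C/[C@H]2C(=C)C(=O)[C@]3(O)COC(C)(C)[C@H]4CC[C@@]2(C)C[C@H]34)OC1(C)C | intermediate
25 | acetaldehyde | CC=O | starting material
26 | 5-acetonyl diketone boronate | CC1(C)OB(/C=C/[C@H]2[C@H](CC(C)=O)C(=O)[C@]3(O)COC(C)(C)[C@H]4CC[C@@]2(C)C[C@H]34)OC1(C)C | intermediate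
27 | 3-methylbut-2-enoic acid | CC(C)=CC(=O)O | starting material
28 | target CNP0237201.1 | CC(=O)C[C@@H]1C(=O)[C@]2(O)COC(C)(C)[C@H]3CC[C@@](C)(C[C@@H]32)[C@H]1/C=C/OC(=O)C=C(C)C | target

**Totals and risks**

Total step count: 18. Longest linear sequence: 18 steps, from 1 to 28.

Steps most likely to fail:

Step 7 (proposed new method). The tertiary C11 radical may be reduced or take up a hydrogen atom before it closes ring B, the enoate may be reduced conjugatively, or the external cyclopropane bond may break. The fallback separates ring enlargement and ring closure with known reactions and sets out from 11. Me3SiI in CH2Cl2 at −40 °C (homo-conjugate opening of the silylated ketone by iodide at the tertiary cyclopropane carbon, then aqueous work-up, which lets C2 settle trans to the isopropenyl group) should give the ring-enlarged tertiary iodide F1. Bu3SnH with AIBN under syringe-pump dilution in benzene at 80 °C then forms the same C11 radical without a one-electron reductant, and 7-exo Giese closure onto the enoate returns to the route at 13.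

Step 10. The tertiary C15 radical or cation may be lost by elimination or reduction before the strained, trans-fused ring C closes. The fallback reverses the polarity of the ether formation and sets out from 15. Mukaiyama hydration of the isopropenyl group (Co(acac)2, PhSiH3, O2, i-PrOH) should give the tertiary alcohol diol F2; selective sulfonylation of the primary allylic hydroxyl (MsCl, Et3N, CH2Cl2, −20 °C) gives the allylic mesylate F3; and NaH in THF closes ring C by intramolecular Williamson displacement at C18, which comes back to the route at 16.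

Step 17. Hydrogen-atom delivery to the C5 radical may occur from the wrong face and give the C5 epimer. The fallback places the carbon group, not the hydrogen, on the face that is open, and sets out from 22. LiN(SiMe3)2 (2.2 equiv, THF, −78 °C) forms the alkoxide and the C5 enolate, and 2-methoxyallyl bromide should give the 5-(2-methoxyallyl) ketone F4, with the side chain on the face that the hydrogen atom would have taken. Mild hydrolysis of the enol ether (aq. oxalic acid, THF) comes back to the route at 26.

Further compounds
F1 | step 7 | methyl (2E)-6-[4-iodo-4-methyl-2-(prop-1-en-2-yl)cyclohexyl]-6-oxohex-2-enoate (acyl and isopropenyl groups trans) | COC(=O)/C=C/CCC(=O)[C@H]1CC(C)(I)CC[C@@H]1C(C)=C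
F2 | step 10 | methyl 2-[5-(hydroxymethyl)-7-(2-hydroxypropan-2-yl)-1-methylbicyclo[4.3.1]dec-4-en-2-yl]acetate | COC(=O)C[C@H]1CC=C(CO)[C@H]2C[C@]1(C)CC[C@@H]2C(C)(C)O
F3 | step 10 | methyl 2-[7-(2-hydroxypropan-2-yl)-1-methyl-5-(methylsulfonyloxymethyl)bicyclo[4.3.1]dec-4-en-2-yl]acetate | COC(=O)C[C@H]1CC=C(COS(C)(=O)=O)[C@H]2C[C@]1(C)CC[C@@H]2C(C)(C)O
F4 | step 17 | 5-(2-methoxyallyl) 3-hydroxy-4-ketone boronate | CC1(C)OB(/C=C/[C@H]2[C@H](CC(=C)OC)C(=O)[C@]3(O)COC(C)(C)[C@H]4CC[C@@]2(C)C[C@H]34)OC1(C)C
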